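**Retrosynthetic overview**

1. The target is a normal-series labdane (labdane numbering throughout): a trans-decalin (ring A: C1–C5, C10; ring B: C5–C10) with C4(CH3)(CO2CH3), C10–CH2OAc and C8=C17, linked through C11–C12 to an α-substituted butenolide (ring L: O–C16(=O)–C13=C14–C15H2).
2. Ring L is opened last, at C13=C14 (intramolecular Horner–Wadsworth–Emmons olefination) and, in the same flask, at C11–C12 (radical conjugate addition). The enabling feature is that in ring L C13 is the lactone α-carbon carrying only the C12 methylene, and C14 is an unsubstituted CH tied to the ring oxygen through C15H2. C12/C13 therefore map onto the CH2=C of a 2-phosphonoacrylate and C14 onto the aldehyde of its 2-oxoethyl ester, giving a C11 iodide of the finished decalin plus one five-carbon reagent.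
3. Rings A and B, the stereocentres C4, C5, C9, C10 and the C8=C17 alkene arise together in one oxidative radical bicyclization (C4–C5, then C9–C10) of an acyclic 2-methyl-3-oxo ester. The C3 oxygen is then removed, and its reduction doubles as the resolution.
4. The acyclic chain comes from geraniol (C5–C9, C11, C17), 2-bromoallyl alcohol (C1, C10, C20), a vinyl ether (C2, C3; a Claisen rearrangement fixes the C5=C10 geometry) and methyl 2-bromopropanoate (C4, C18, C19).
5. Ring order: A then B (step 8), ring L last (step 16).

Key step: step 16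

Remark on the chemistry: the bicyclic keto ester of step 8 is formed as a racemate and the single enantiomer is secured by the catalyst-controlled reduction of step 9 (a kinetic resolution); 2-bromoprop-2-en-1-ol and allyl diethylphosphonoacetate are taken as purchasable.

**Route**

Step 1
Reactants: 1 geraniol
Product: 2 geranyl tert-butyldiphenylsilyl ether
Conditions: TBDPSCl, imidazole, DMF, 0 °C to rt
Reagents that add atoms: tert-butyldiphenylsilyl chloride CC(C)(C)[Si](Cl)(c1ccccc1)c1ccccc1
Why: Silylation of the primary allylic alcohol gives an ether robust enough for the acetic acid, organolithium and zinc steps that follow.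

Step 2
Reactants: 2 geranyl tert-butyldiphenylsilyl ether
Product: 4 (E)-6-[(tert-butyldiphenylsilyl)oxy]-4-methylhex-4-enal, via secondary ozonide 3 (not isolated)
Conditions: O3 (one equivalent), CH2Cl2, −78 °C; then Me2S, −78 °C to rt
Reagents that add atoms: ozone [O-][O+]=O
Why: Chemoselective ozonolysis, since the remote trisubstituted alkene is more electron-rich than the one deactivated by the allylic silyloxy group and should be cleaved first; the E-alkene is untouched.

Step 3
Reactants: 4 (E)-6-[(tert-butyldiphenylsilyl)oxy]-4-methylhex-4-enal; 5 2-bromoprop-2-en-1-ol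
Product: 7 (E)-8-[(tert-butyldiphenylsilyl)oxy]-6-methyl-2-methylideneoct-6-ene-1,3-diol (racemic), via lithium 2-lithioprop-2-en-1-olate 6 (not isolated)
Conditions: 5, t-BuLi (3 equiv), Et2O, −78 to 0 °C; then 4, −78 °C; H2O
Reagents that add atoms: none
Why: Bromine–lithium exchange gives a β-oxido vinyllithium that cannot β-eliminate and adds 1,2 to the aldehyde; the carbinol centre forms as a racemate and is erased again in step 5.

Step 4
Reactants: 7 (E)-8-[(tert-butyldiphenylsilyl)oxy]-6-methyl-2-methylideneoct-6-ene-1,3-diol
Product: 8 (E)-8-[(tert-butyldiphenylsilyl)oxy]-3-hydroxy-6-methyl-2-methylideneoct-6-en-1-yl acetate (racemic)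
Conditions: AcCl, 2,4,6-collidine, CH2Cl2, −78 °C
Reagents that add atoms: acetyl chloride CC(Cl)=O
Why: Kinetically selective acylation of the primary over the secondary allylic hydroxyl; the future C20 acetate is installed now because a free C20 hydroxyl beside the axial C19 ester would lactonise later.

Step 5
Reactants: 8 (E)-8-[(tert-butyldiphenylsilyl)oxy]-3-hydroxy-6-methyl-2-methylideneoct-6-en-1-yl acetate
Product: 10 (2Z,6E)-8-[(tert-butyldiphenylsilyl)oxy]-6-methyl-2-(3-oxopropyl)octa-2,6-dien-1-yl acetate, via allyl vinyl ether 9 (not isolated)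
Conditions: butyl vinyl ether, Pd(OCOCF3)2 (cat.), 1,10-phenanthroline, Et3N, 75 °C; then xylene, 140 °C
Reagents that add atoms: butyl vinyl ether C=COCCCC
Why: Transfer vinylation catalysed by divalent palladium, then an aliphatic Claisen rearrangement through a chair transition state with the C6 chain pseudo-equatorial, which should place the new C1–C2 bond trans to that chain and the CH2OAc group cis to it (the minor geometric isomer is removed by chromatography).

Step 6
Reactants: 10 (2Z,6E)-8-[(tert-butyldiphenylsilyl)oxy]-6-methyl-2-(3-oxopropyl)octa-2,6-dien-1-yl acetate; 11 methyl 2-bromopropanoate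
Product: 13 methyl (6Z,10E)-6-(acetoxymethyl)-12-[(tert-butyldiphenylsilyl)oxy]-3-hydroxy-2,10-dimethyldodeca-6,10-dienoate (diastereomer mixture), via bromozinc enolate 12 (not isolated)
Conditions: 11, Zn (Me3SiCl-activated), THF, 40 °C; cold 0.5 M HCl
Reagents that add atoms: none
Why: Reformatsky reaction, in which the zinc enolate adds to the aldehyde but is too weak a nucleophile to attack the acetate; the new centres at C3 and C4 are removed or reset in steps 7 and 8.

Step 7
Reactants: 13 methyl (6Z,10E)-6-(acetoxymethyl)-12-[(tert-butyldiphenylsilyl)oxy]-3-hydroxy-2,10-dimethyldodeca-6,10-dienoate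
Product: 14 methyl (6Z,10E)-6-(acetoxymethyl)-12-[(tert-butyldiphenylsilyl)oxy]-2,10-dimethyl-3-oxododeca-6,10-dienoate
Conditions: Dess–Martin periodinane, NaHCO3, CH2Cl2, 0 °C to rt
Reagents that add atoms: none
Why: Dess–Martin oxidation of the secondary alcohol under buffered neutral conditions should give the β-keto ester without touching the allylic acetate or the silyl ether.

Step 8
Reactants: 14 methyl (6Z,10E)-6-(acetoxymethyl)-12-[(tert-butyldiphenylsilyl)oxy]-2,10-dimethyl-3-oxododeca-6,10-dienoate
Product: 15 rac-methyl 4a-(acetoxymethyl)-5-{[(tert-butyldiphenylsilyl)oxy]methyl}-1-methyl-6-methylidene-2-oxodecahydronaphthalene-1-carboxylate (trans-fused; 3-oxo, 4β-CO2Me, 4α-Me, 5α-H, 9β-CH2OSi, 10β-CH2OAc)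
Conditions: Mn(OAc)3·2H2O (2.2 equiv), Cu(OAc)2·H2O (1 equiv), degassed AcOH, rt
Reagents that add atoms: none
Why: Oxidative free-radical polyene bicyclization, in which the C4 radical of the trivalent-manganese enolate closes ring A 6-endo on C5 and the tertiary C10 radical closes ring B 6-endo on C9 through chair–chair transition states, so the two alkene geometries should translate into the trans ring fusion with the C4 ester axial (cis to C10–CH2OAc) and the C9 substituent equatorial, and divalent copper oxidises the tertiary C8 radical to the less substituted C8=C17 alkene.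

Step 9
Reactants: 15 rac-methyl 4a-(acetoxymethyl)-5-{[(tert-butyldiphenylsilyl)oxy]methyl}-1-methyl-6-methylidene-2-oxodecahydronaphthalene-1-carboxylate
Product: 16 methyl 4a-(acetoxymethyl)-5-{[(tert-butyldiphenylsilyl)oxy]methyl}-2-hydroxy-1-methyl-6-methylidenedecahydronaphthalene-1-carboxylate (single enantiomer, normal series, 3β-OH = 3S)
Conditions: (R)-2-methyl-CBS-oxazaborolidine (20 mol %), catecholborane (0.55 equiv), toluene, −78 °C; pH 7 buffer; chromatography
Reagents that add atoms: none
Why: Corey–Bakshi–Shibata reduction run as a kinetic resolution, in which the (R)-catalyst delivers hydride to the face that gives the 3S alcohol; for the normal-series enantiomer this is the substrate-preferred axial α-face attack and for its mirror image the hindered equatorial attack, so only the wanted enantiomer should be reduced quickly, and this fixes the absolute configuration of C4, C5, C9 and C10 (catecholborane spares the alkene).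

Step 10
Reactants: 16 methyl 4a-(acetoxymethyl)-5-{[(tert-butyldiphenylsilyl)oxy]methyl}-2-hydroxy-1-methyl-6-methylidenedecahydronaphthalene-1-carboxylate
Product: 17 the O-(1H-imidazol-1-ylcarbonothioyl) derivative of 16 at the C3 oxygen
Conditions: 1,1'-thiocarbonyldiimidazole, DMAP, ClCH2CH2Cl, 70 °C
Reagents that add atoms: 1,1'-thiocarbonyldiimidazole S=C(n1ccnc1)n1ccnc1
Why: Thioacylation of the equatorial secondary alcohol prepares the Barton–McCombie deoxygenation; no stereocentre is affected.

Step 11
Reactants: 17 the O-(1H-imidazol-1-ylcarbonothioyl) derivative of 16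
Product: 18 methyl 4a-(acetoxymethyl)-5-{[(tert-butyldiphenylsilyl)oxy]methyl}-1-methyl-6-methylidenedecahydronaphthalene-1-carboxylate
Conditions: Bu3SnH, AIBN (cat.), toluene, 100 °C
Reagents that add atoms: none
Why: Barton–McCombie deoxygenation, in which the stannyl radical adds to C=S, β-scission gives the secondary C3 radical and this takes hydrogen from the stannane; the radical is remote from the alkene and from all stereocentres.

Step 12
Reactants: 18 methyl 4a-(acetoxymethyl)-5-{[(tert-butyldiphenylsilyl)oxy]methyl}-1-methyl-6-methylidenedecahydronaphthalene-1-carboxylate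
Product: 19 methyl 4a-(acetoxymethyl)-5-(hydroxymethyl)-1-methyl-6-methylidenedecahydronaphthalene-1-carboxylate
Conditions: HF·pyridine, pyridine, THF, 0 °C to rt
Reagents that add atoms: none
Why: Fluoride-mediated desilylation under buffered, non-basic conditions, so the C20 acetate should neither migrate nor be cleaved and the exocyclic alkene should not isomerise.

Step 13
Reactants: 19 methyl 4a-(acetoxymethyl)-5-(hydroxymethyl)-1-methyl-6-methylidenedecahydronaphthalene-1-carboxylate
Product: 20 methyl 4a-(acetoxymethyl)-5-(iodomethyl)-1-methyl-6-methylidenedecahydronaphthalene-1-carboxylate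
Conditions: I2, PPh3, imidazole, CH2Cl2, 0 °C to rt
Reagents that add atoms: iodine II
Why: Appel-type iodination (SN2 displacement of the alkoxyphosphonium at primary C11); C9 is not involved.

Step 14
Reactants: 21 allyl diethylphosphonoacetate
Product: 23 prop-2-en-1-yl 2-(diethoxyphosphoryl)prop-2-enoate, via allyloxy adduct 22 (not isolated)
Conditions: (CH2O)n, piperidine (cat.), allyl alcohol, 80 °C; then TsOH (cat.), toluene, reflux (allyl alcohol distilled off)
Reagents that add atoms: formaldehyde (as paraformaldehyde) C=O
Why: Knoevenagel-type alkoxymethylation of the phosphonoacetate followed by acid-catalysed elimination, the standard entry to 2-phosphonoacrylates; allyl alcohol replaces methanol so that ester exchange is degenerate.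

Step 15
Reactants: 23 prop-2-en-1-yl 2-(diethoxyphosphoryl)prop-2-enoate
Product: 25 2-oxoethyl 2-(diethoxyphosphoryl)prop-2-enoate, via secondary ozonide 24 (not isolated)
Conditions: O3 (one equivalent), CH2Cl2, −78 °C; then Me2S; used crude
Reagents that add atoms: ozone [O-][O+]=O
Why: Chemoselective ozonolysis, since the monosubstituted allyl alkene should react far faster with electrophilic ozone than the alkene carrying both the phosphoryl and the ester group.

Step 16
Reactants: 20 methyl 4a-(acetoxymethyl)-5-(iodomethyl)-1-methyl-6-methylidenedecahydronaphthalene-1-carboxylate; 25 2-oxoethyl 2-(diethoxyphosphoryl)prop-2-enoate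
Product: 27 methyl 20-acetoxylabda-8(17),13-dien-16,15-olid-19-oate (target), via phosphonate adduct 26 (not isolated)
Conditions: 25 (2 equiv), (Me3Si)3SiH, Et3B (cat.), air, CH2Cl2, 0 °C to rt; then LiCl, i-Pr2NEt, MeCN, 0 °C to rt, same flask
Reagents that add atoms: none
Why: Proposed new method: the silyl radical abstracts iodine from 20, the primary C11 radical adds to the CH2 terminus of the doubly activated alkene of 25 (new C11–C12 bond) and the phosphonate- and ester-stabilised C13 radical takes hydrogen from the silane to give 26; on adding LiCl and amine (Masamune–Roush conditions) the C13 carbanion attacks the tethered aldehyde carbon C14 and syn-elimination of diethyl phosphate forms C13=C14. The closest known reactions are the Giese addition of alkyl iodides to 2-phosphonoacrylates, the conjugate addition/Horner–Wadsworth–Emmons sequence of the same acceptors with an added aldehyde, and the intramolecular Horner–Wadsworth–Emmons closure of phosphonoacetates of α-hydroxy carbonyl compounds to butenolides; what is new is their union in one flask on an acceptor that carries its own aldehyde. Ring L (O–C16–C13=C14–C15) is closed 5-exo-trig by attack of C13 on the C14 carbonyl across the ester tether, through the s-cis ester conformer as in known butenolide-forming olefinations. No stereocentre is formed, and C9 is untouched because the radical sits on C11 and the base stage is too mild to epimerise any centre. The step needs chemoselective radical addition to the phosphonoacrylate in the presence of the aldehyde and the C8=C17 alkene, which the nucleophilic character of the primary radical and the reversibility of its 3-exo attack on C8=C17 should secure, and a regiospecific olefination, which the phosphonate guarantees because the double bond can only form between C13 and C14.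

**Compound list**

1 | geraniol | CC(C)=CCC/C(C)=C/CO | starting material
2 | geranyl tert-butyldiphenylsilyl ether | CC(C)=CCC/C(C)=C/CO[Si](c1ccccc1)(c1ccccc1)C(C)(C)C | intermediate
3 | secondary ozonide of the remote alkene of 2 | CC1(C)OOC(CC/C(C)=C/CO[Si](c2ccccc2)(c2ccccc2)C(C)(C)C)O1 | intermediate (not isolated)
4 | (E)-6-[(tert-butyldiphenylsilyl)oxy]-4-methylhex-4-enal | O=CCC/C(C)=C/CO[Si](c1ccccc1)(c1ccccc1)C(C)(C)C | intermediate
5 | 2-bromoprop-2-en-1-ol | OCC(Br)=C | starting material
6 | lithium 2-lithioprop-2-en-1-olate | [Li]OCC([Li])=C | intermediate (not isolated)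
7 | (E)-8-[(tert-butyldiphenylsilyl)oxy]-6-methyl-2-methylideneoct-6-ene-1,3-diol (racemic) | C=C(CO)C(O)CC/C(C)=C/CO[Si](c1ccccc1)(c1ccccc1)C(C)(C)C | intermediate
8 | (E)-8-[(tert-butyldiphenylsilyl)oxy]-3-hydroxy-6-methyl-2-methylideneoct-6-en-1-yl acetate (racemic) | CC(=O)OCC(=C)C(O)CC/C(C)=C/CO[Si](c1ccccc1)(c1ccccc1)C(C)(C)C | intermediate
9 | vinyl ether of 8 at the secondary oxygen (racemic) | C=COC(CC/C(C)=C/CO[Si](c1ccccc1)(c1ccccc1)C(C)(C)C)C(=C)COC(C)=O | intermediate (not isolated)
10 | (2Z,6E)-8-[(tert-butyldiphenylsilyl)oxy]-6-methyl-2-(3-oxopropyl)octa-2,6-dien-1-yl acetate | O=CCC/C(COC(C)=O)=C/CC/C(C)=C/CO[Si](c1ccccc1)(c1ccccc1)C(C)(C)C | intermediate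
11 | methyl 2-bromopropanoate (racemic) | CC(Br)C(=O)OC | starting material
12 | bromozinc enolate of methyl propanoate (C-bound form) | COC(=O)C(C)[Zn]Br | intermediate (not isolated)
13 | methyl (6Z,10E)-6-(acetoxymethyl)-12-[(tert-butyldiphenylsilyl)oxy]-3-hydroxy-2,10-dimethyldodeca-6,10-dienoate (diastereomer mixture) | COC(=O)C(C)C(O)CC/C(COC(C)=O)=C/CC/C(C)=C/CO[Si](c1ccccc1)(c1ccccc1)C(C)(C)C | intermediate
14 | methyl (6Z,10E)-6-(acetoxymethyl)-12-[(tert-butyldiphenylsilyl)oxy]-2,10-dimethyl-3-oxododeca-6,10-dienoate | COC(=O)C(C)C(=O)CC/C(COC(C)=O)=C/CC/C(C)=C/CO[Si](c1ccccc1)(c1ccccc1)C(C)(C)C | intermediate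
15 | rac-methyl 4a-(acetoxymethyl)-5-{[(tert-butyldiphenylsilyl)oxy]methyl}-1-methyl-6-methylidene-2-oxodecahydronaphthalene-1-carboxylate (racemate; SMILES shows the normal-series enantiomer: 4β-CO2Me, 5α-H, 9β-CH2OSi, 10β-CH2OAc) | C=C1CC[C@@H]2[C@](COC(C)=O)(CCC(=O)[C@]2(C)C(=O)OC)[C@H]1CO[Si](c1ccccc1)(c1ccccc1)C(C)(C)C | intermediate
16 | 3β-hydroxy (3S) compound from 15, single enantiomer | C=C1CC[C@@H]2[C@](COC(C)=O)(CC[C@H](O)[C@]2(C)C(=O)OC)[C@H]1CO[Si](c1ccccc1)(c1ccccc1)C(C)(C)C | intermediate
17 | O-(1H-imidazol-1-ylcarbonothioyl) derivative of 16 | C=C1CC[C@@H]2[C@](COC(C)=O)(CC[C@H](OC(=S)n3ccnc3)[C@]2(C)C(=O)OC)[C@H]1CO[Si](c1ccccc1)(c1ccccc1)C(C)(C)C | intermediate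
18 | methyl 4a-(acetoxymethyl)-5-{[(tert-butyldiphenylsilyl)oxy]methyl}-1-methyl-6-methylidenedecahydronaphthalene-1-carboxylate (4β-CO2Me, 5α-H, 9β-CH2OSi, 10β-CH2OAc) | C=C1CC[C@@H]2[C@](COC(C)=O)(CCC[C@]2(C)C(=O)OC)[C@H]1CO[Si](c1ccccc1)(c1ccccc1)C(C)(C)C | intermediate
19 | methyl 4a-(acetoxymethyl)-5-(hydroxymethyl)-1-methyl-6-methylidenedecahydronaphthalene-1-carboxylate (same configuration) | C=C1CC[C@@H]2[C@](COC(C)=O)(CCC[C@]2(C)C(=O)OC)[C@H]1CO | intermediate
20 | methyl 4a-(acetoxymethyl)-5-(iodomethyl)-1-methyl-6-methylidenedecahydronaphthalene-1-carboxylate (same configuration) | C=C1CC[C@@H]2[C@](COC(C)=O)(CCC[C@]2(C)C(=O)OC)[C@H]1CI | intermediate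
21 | allyl diethylphosphonoacetate | C=CCOC(=O)CP(=O)(OCC)OCC | starting material
22 | prop-2-en-1-yl 2-(diethoxyphosphoryl)-3-(prop-2-en-1-yloxy)propanoate | C=CCOCC(C(=O)OCC=C)P(=O)(OCC)OCC | intermediate (not isolated)
23 | prop-2-en-1-yl 2-(diethoxyphosphoryl)prop-2-enoate | C=CCOC(=O)C(=C)P(=O)(OCC)OCC | intermediate
24 | (1,2,4-trioxolan-3-yl)methyl 2-(diethoxyphosphoryl)prop-2-enoate | C=C(C(=O)OCC1OCOO1)P(=O)(OCC)OCC | intermediate (not isolated)
25 | 2-oxoethyl 2-(diethoxyphosphoryl)prop-2-enoate | C=C(C(=O)OCC=O)P(=O)(OCC)OCC | intermediate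
26 | 2-oxoethyl 2-(diethoxyphosphoryl)-4-(decalinyl)butanoate, the conjugate adduct of the C11 radical of 20 to 25 (C13 epimers) | C=C1CC[C@@H]2[C@](COC(C)=O)(CCC[C@]2(C)C(=O)OC)[C@H]1CCC(C(=O)OCC=O)P(=O)(OCC)OCC | intermediate (not isolated)
27 | methyl (1S,4aS,5S,8aR)-4a-(acetoxymethyl)-1-methyl-6-methylidene-5-[2-(2-oxo-2,5-dihydrofuran-3-yl)ethyl]decahydronaphthalene-1-carboxylate | C=C1CC[C@@H]2[C@](COC(C)=O)(CCC[C@]2(C)C(=O)OC)[C@H]1CCC1=CCOC1=O | target

**Step count and risks**

Total step count: 16. Longest linear sequence: 14 (steps 1–13 and 16); steps 14–15 make the reagent for step 16.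

Steps most likely to fail:

1. Step 16 (proposed new method). The aldehyde-bearing acceptor may be consumed by oligomerisation or hydrosilylation before the C11 radical adds, or the base stage may stall or isomerise the butenolide. Fallback by metathesis, setting out from 20: tin-mediated radical allylation [(Bu3Sn)2, hν, benzene] with allyl 2-[(phenylsulfonyl)methyl]prop-2-enoate (C=CCOC(=O)C(=C)CS(=O)(=O)c1ccccc1), by addition of the C11 radical and β-loss of the sulfonyl radical, gives allyl 2-methylidene-4-(decalinyl)butanoate F1. Ring-closing metathesis of F1 with RuCl2(=CHPh)(PCy3)(H2IMes) (second-generation Grubbs catalyst) in CH2Cl2 at 40 °C forms the same C13=C14 bond and comes back to the route at 27.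

2. Step 8. The tertiary C10 radical may be oxidised by divalent copper before ring B closes, and β-hydride loss from C8 may be unselective.

3. Step 9. The rate difference between the enantiomers may be too small if substrate control overrides catalyst control. Fallback by enzymatic resolution, setting out from racemic 15: full reduction with NaBH4, then steps 10–12 on racemic material give racemic 19. Burkholderia cepacia lipase (Amano PS) with vinyl acetate acylates the C11 hydroxyl of one enantiomer; by analogy with the parent drimane alcohol the normal-series enantiomer is expected to react, giving methyl 4a,5-bis(acetoxymethyl)-1-methyl-6-methylidenedecahydronaphthalene-1-carboxylate F2, which is separated from the unreacted mirror-image alcohol. The same lipase in phosphate buffer then removes only the unhindered C11 acetate of F2 and comes back at 19. If the enzyme prefers the other enantiomer, the unreacted alcohol is 19 itself.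

Further compounds
F1 | step 16 | allyl 2-methylidene-4-(decalinyl)butanoate (decalin core and configuration as in 20) | C=C1CC[C@@H]2[C@](COC(C)=O)(CCC[C@]2(C)C(=O)OC)[C@H]1CCC(=C)C(=O)OCC=C
F2 | step 9 | methyl 4a,5-bis(acetoxymethyl)-1-methyl-6-methylidenedecahydronaphthalene-1-carboxylate (normal series) | C=C1CC[C@@H]2[C@](COC(C)=O)(CCC[C@]2(C)C(=O)OC)[C@H]1COC(C)=O
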